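**Retrosynthetic overview**
1. Target 22 ⇐ dimethoxyquinone 21 (hydrolysis of the OMe next to the side chain) ⇐ tetramethoxyarene 20 (oxidative demethylation).
2. 20 ⇐ (E)-alkenylalane 19 + benzylic chloride 18, a late sp2–sp3 union of a C14 terpenoid half and a C11 arene half; the (E)-alkene comes from Zr-catalysed methylalumination of alkyne 10.
3. 18 ⇐ 1,2,4,5-tetramethoxybenzene 14 (formylation, reduction, chlorination) ⇐ hydroquinone 11 (methylation, dibromination, Cu-catalysed methoxylation).
4. 10 ⇐ iodide 9 + acetylide ⇐ ester 7 ⇐ Johnson–Claisen rearrangement (1,3-chirality transfer) of (R)-allylic alcohol 5 ⇐ CBS reduction of enone 4.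
5. Ring order: only the cyclohexene is built (Robinson annulation of 1 + 2, step 1); the oxygenated ring is carried as a benzene and becomes the quinone in step 14.

Assumption: the structure is taken exactly as drawn, (S) at the ring CH and (E) at the side-chain alkene.

**Terpenoid half**

Step 1
Reactants: 1 isobutyraldehyde (2-methylpropanal); 2 ethyl vinyl ketone (pent-1-en-3-one)
Product: 4 2,4,4-trimethylcyclohex-2-en-1-one, via 2,2-dimethyl-5-oxoheptanal 3 (not isolated)
Conditions: H2SO4 (cat.), 45–50 °C; then toluene, reflux, Dean–Stark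
Reagents that add atoms: none
Why: Acid-catalysed Robinson annulation (Michael addition, then aldol condensation through the ethyl-ketone CH2); the aldehyde has a single α-H, which fixes the 4,4-dimethyl pattern and the 2-methyl enone.

Step 2
Reactants: 4 2,4,4-trimethylcyclohex-2-en-1-one
Product: 5 (1R)-2,4,4-trimethylcyclohex-2-en-1-ol
Conditions: (S)-2-methyl-CBS-oxazaborolidine (10 mol %), BH3·SMe2 (0.6 equiv), THF, −20 °C; MeOH quench
Reagents that add atoms: none
Why: Corey–Bakshi–Shibata reduction; the α-methylated alkenyl arm acts as the large group, so the (S)-catalyst delivers hydride to give the (R)-carbinol by clean 1,2-reduction.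

Step 3
Reactants: 5 (1R)-2,4,4-trimethylcyclohex-2-en-1-ol
Product: 7 methyl 2-[(1S)-2,6,6-trimethylcyclohex-2-en-1-yl]acetate, via mixed ketene acetal 6 (not isolated)
Conditions: MeC(OMe)3 (7 equiv), EtCO2H (10 mol %), xylene, 140 °C, MeOH distilled off
Reagents that add atoms: trimethyl orthoacetate, CC(OC)(OC)OC
Why: Johnson orthoester Claisen rearrangement; the suprafacial [3,3] shift forms the C–C bond on the ring face that carried oxygen, so (R) at the carbinol becomes (S) at the carbon next to the gem-dimethyl group and the alkene moves to the methyl-bearing position.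

Step 4
Reactants: 7 methyl 2-[(1S)-2,6,6-trimethylcyclohex-2-en-1-yl]acetate
Product: 8 2-[(1S)-2,6,6-trimethylcyclohex-2-en-1-yl]ethan-1-ol
Conditions: LiAlH4, Et2O, 0 °C; then H2O, aq. NaOH
Reagents that add atoms: none
Why: Hydride reduction of an ester to the primary alcohol; the isolated trisubstituted alkene and the non-epimerisable stereocentre are untouched.

Step 5
Reactants: 8 2-[(1S)-2,6,6-trimethylcyclohex-2-en-1-yl]ethan-1-ol
Product: 9 (6S)-6-(2-iodoethyl)-1,5,5-trimethylcyclohex-1-ene
Conditions: PPh3, I2, imidazole, CH2Cl2, 0 °C → rt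
Reagents that add atoms: iodine, [I][I]
Why: Appel-type (Garegg–Samuelsson) iodination of an unhindered primary alcohol by SN2 displacement.

Step 6
Reactants: 9 (6S)-6-(2-iodoethyl)-1,5,5-trimethylcyclohex-1-ene
Product: 10 (6S)-6-(but-3-yn-1-yl)-1,5,5-trimethylcyclohex-1-ene
Conditions: LiC≡CH·H2NCH2CH2NH2 (1.5 equiv), DMSO, 10 °C → rt
Reagents that add atoms: lithium acetylide (ethylenediamine complex), [Li]C#C.NCCN
Why: SN2 alkylation of acetylide by a primary iodide with no β-branching in a dipolar aprotic solvent; elimination is minor.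

**Arene half**

Step 7
Reactants: 11 hydroquinone (benzene-1,4-diol)
Product: 12 1,4-dimethoxybenzene
Conditions: Me2SO4 (2.5 equiv), K2CO3, acetone, reflux
Reagents that add atoms: dimethyl sulfate, COS(=O)(=O)OC
Why: Williamson O-methylation of both phenols.

Step 8
Reactants: 12 1,4-dimethoxybenzene
Product: 13 1,4-dibromo-2,5-dimethoxybenzene
Conditions: Br2 (2.1 equiv), AcOH, rt
Reagents that add atoms: bromine, BrBr
Why: Electrophilic aromatic bromination; each OMe directs ortho and the second bromine enters para to the first, giving the 2,5-pattern.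

Step 9
Reactants: 13 1,4-dibromo-2,5-dimethoxybenzene
Product: 14 1,2,4,5-tetramethoxybenzene
Conditions: NaOMe (6 equiv), CuBr (20 mol %), MeOH/DMF, 110 °C
Reagents that add atoms: sodium methoxide, [Na+].[O-]C
Why: Ullmann-type copper-catalysed methoxylation of both aryl bromides.

Step 10
Reactants: 14 1,2,4,5-tetramethoxybenzene
Product: 16 2,3,5,6-tetramethoxybenzaldehyde, via (2,3,5,6-tetramethoxyphenyl)lithium 15 (not isolated)
Conditions: n-BuLi (1.05 equiv), TMEDA, THF, 0 °C; DMF, 0 °C → rt; 1 M HCl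
Reagents that add atoms: n-butyllithium, [Li]CCCC (supplies only the lithium of 15); N,N-dimethylformamide, CN(C)C=O
Why: Directed ortho-metalation at a CH flanked by two methoxy groups, then Bouveault formylation; one equivalent of base keeps it to monolithiation.

Step 11
Reactants: 16 2,3,5,6-tetramethoxybenzaldehyde
Product: 17 (2,3,5,6-tetramethoxyphenyl)methanol
Conditions: NaBH4, MeOH, 0 °C
Reagents that add atoms: none
Why: Borohydride reduction of an aryl aldehyde to the benzylic alcohol.

Step 12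
Reactants: 17 (2,3,5,6-tetramethoxyphenyl)methanol
Product: 18 3-(chloromethyl)-1,2,4,5-tetramethoxybenzene
Conditions: SOCl2 (1.2 equiv), CH2Cl2, 0 °C; used at once
Reagents that add atoms: thionyl chloride, O=S(Cl)Cl
Why: Chlorodehydroxylation of an activated benzylic alcohol; the chloride is chosen over the bromide for stability on this electron-rich ring.

**Union and end game**

Step 13
Reactants: 10 (6S)-6-(but-3-yn-1-yl)-1,5,5-trimethylcyclohex-1-ene; 18 3-(chloromethyl)-1,2,4,5-tetramethoxybenzene
Product: 20 1,2,4,5-tetramethoxy-3-{(2E)-3-methyl-5-[(1S)-2,6,6-trimethylcyclohex-2-en-1-yl]pent-2-en-1-yl}benzene, via (E)-alkenyldimethylalane 19 (not isolated)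
Conditions: AlMe3 (2.0 equiv), Cp2ZrCl2 (0.25 equiv), ClCH2CH2Cl, rt, 12 h; volatiles and excess AlMe3 removed in vacuo; THF, 18 (0.9 equiv), NiCl2(PPh3)2 (5 mol %) pre-reduced with n-BuLi (10 mol %) to zerovalent nickel, rt; cold dilute HCl
Reagents that add atoms: trimethylaluminium, C[Al](C)C (one CH3 stays in 20; the AlMe2 group only in 19)
Why: Negishi zirconium-catalysed methylalumination adds Me and Al syn with Al at the terminal carbon, fixing the (E)-alkene; nickel-catalysed alkenyl–benzyl cross-coupling then proceeds with retention and cannot transpose because the allylic unit is created by the coupling itself.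

Step 14
Reactants: 20 the tetramethoxyarene from step 13
Product: 21 2,5-dimethoxy-3-{(2E)-3-methyl-5-[(1S)-2,6,6-trimethylcyclohex-2-en-1-yl]pent-2-en-1-yl}cyclohexa-2,5-diene-1,4-dione
Conditions: (NH4)2Ce(NO3)6 (2.5 equiv), MeCN/H2O 2:1, 0 °C, 20 min
Reagents that add atoms: water, O
Why: Oxidative demethylation of a para-dimethoxyarene by tetravalent cerium; the arene has a mirror plane through the alkyl carbon, so either para pair gives the same 2,5-dimethoxyquinone, and the alkenes survive the short cold reaction.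

Step 15
Reactants: 21 the dimethoxyquinone from step 14
Product: 22 2-hydroxy-5-methoxy-3-{(2E)-3-methyl-5-[(1S)-2,6,6-trimethylcyclohex-2-en-1-yl]pent-2-en-1-yl}cyclohexa-2,5-diene-1,4-dione
Conditions: NaOH (1 M aq, 2 equiv), THF/MeOH, 0 °C → rt, N2; then 1 M HCl to pH 3
Reagents that add atoms: sodium hydroxide, [Na+].[OH-]
Why: Addition–elimination (vinylogous ester saponification); the methoxy flanked by the side chain is twisted out of conjugation and is displaced first, and the resulting hydroxyquinone anion resists a second hydrolysis.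

**Compound list**
1 | isobutyraldehyde | CC(C)C=O | starting material
2 | ethyl vinyl ketone (pent-1-en-3-one) | CCC(=O)C=C | starting material
3 | 2,2-dimethyl-5-oxoheptanal | CCC(=O)CCC(C)(C)C=O | intermediate
4 | 2,4,4-trimethylcyclohex-2-en-1-one | CC1=CC(C)(C)CCC1=O | intermediate
5 | (1R)-2,4,4-trimethylcyclohex-2-en-1-ol | O[C@H]1C(C)=CC(C)(C)CC1 | intermediate
6 | (6R)-6-[(1-methoxyethenyl)oxy]-1,3,3-trimethylcyclohex-1-ene (mixed ketene acetal) | C=C(OC)O[C@H]1C(C)=CC(C)(C)CC1 | intermediate
7 | methyl 2-[(1S)-2,6,6-trimethylcyclohex-2-en-1-yl]acetate | COC(=O)C[C@@H]1C(C)=CCCC1(C)C | intermediate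
8 | 2-[(1S)-2,6,6-trimethylcyclohex-2-en-1-yl]ethan-1-ol | OCC[C@@H]1C(C)=CCCC1(C)C | intermediate
9 | (6S)-6-(2-iodoethyl)-1,5,5-trimethylcyclohex-1-ene | ICC[C@@H]1C(C)=CCCC1(C)C | intermediate
10 | (6S)-6-(but-3-yn-1-yl)-1,5,5-trimethylcyclohex-1-ene | C#CCC[C@@H]1C(C)=CCCC1(C)C | intermediate
11 | hydroquinone | Oc1ccc(O)cc1 | starting material
12 | 1,4-dimethoxybenzene | COc1ccc(OC)cc1 | intermediate
13 | 1,4-dibromo-2,5-dimethoxybenzene | COc1cc(Br)c(OC)cc1Br | intermediate
14 | 1,2,4,5-tetramethoxybenzene | COc1cc(OC)c(OC)cc1OC | intermediate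
15 | (2,3,5,6-tetramethoxyphenyl)lithium | [Li]c1c(OC)c(OC)cc(OC)c1OC | intermediate
16 | 2,3,5,6-tetramethoxybenzaldehyde | O=Cc1c(OC)c(OC)cc(OC)c1OC | intermediate
17 | (2,3,5,6-tetramethoxyphenyl)methanol | OCc1c(OC)c(OC)cc(OC)c1OC | intermediate
18 | 3-(chloromethyl)-1,2,4,5-tetramethoxybenzene | ClCc1c(OC)c(OC)cc(OC)c1OC | intermediate
19 | dimethyl{(1E)-2-methyl-4-[(1S)-2,6,6-trimethylcyclohex-2-en-1-yl]but-1-en-1-yl}alumane | C[Al](C)/C=C(\C)CC[C@@H]1C(C)=CCCC1(C)C | intermediate
20 | 1,2,4,5-tetramethoxy-3-{(2E)-3-methyl-5-[(1S)-2,6,6-trimethylcyclohex-2-en-1-yl]pent-2-en-1-yl}benzene | COc1cc(OC)c(OC)c(C/C=C(\C)CC[C@@H]2C(C)=CCCC2(C)C)c1OC | intermediate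
21 | 2,5-dimethoxy-3-{(2E)-3-methyl-5-[(1S)-2,6,6-trimethylcyclohex-2-en-1-yl]pent-2-en-1-yl}cyclohexa-2,5-diene-1,4-dione | COC1=CC(=O)C(OC)=C(C/C=C(\C)CC[C@@H]2C(C)=CCCC2(C)C)C1=O | intermediate
22 | 2-hydroxy-5-methoxy-3-{(2E)-3-methyl-5-[(1S)-2,6,6-trimethylcyclohex-2-en-1-yl]pent-2-en-1-yl}cyclohexa-2,5-diene-1,4-dione | COC1=CC(=O)C(O)=C(C/C=C(\C)CC[C@@H]2C(C)=CCCC2(C)C)C1=O | target

**Totals**
Total step count: 15.
Longest linear sequence: 9 steps (steps 1–6, then 13–15; the arene branch, steps 7–12 then 13–15, is equally long).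

**Three steps most likely to fail**

Step 3 (Claisen rearrangement onto the carbon next to the quaternary centre; risk of a stalled reaction or acid-promoted loss of ee). The fallback sets out from 5 and comes back at 8. It replaces the acidic orthoester process at 140 °C by an ester-enolate (Ireland–Claisen) rearrangement below 70 °C. Alcohol 5 is acetylated (Ac2O, pyridine, DMAP) to (1R)-2,4,4-trimethylcyclohex-2-en-1-yl acetate F1. LiN(iPr)2 and Me3SiCl in THF at −78 °C give (6R)-1,3,3-trimethyl-6-({1-[(trimethylsilyl)oxy]ethenyl}oxy)cyclohex-1-ene F2. Warming to 60 °C rearranges it suprafacially to trimethylsilyl 2-[(1S)-2,6,6-trimethylcyclohex-2-en-1-yl]acetate F3. Aqueous work-up gives 2-[(1S)-2,6,6-trimethylcyclohex-2-en-1-yl]acetic acid F4, and LiAlH4 reduction of F4 gives 8.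

Step 13 (nickel-catalysed alkenyl–benzyl coupling; risk of methylation or homocoupling of the electron-rich chloride 18). The fallback sets out from 10 (through alane 19) and from 14 (through aryllithium 15) and comes back at 20. It reverses the polarity, with the arene as nucleophile and the terpenoid as allylic electrophile. Alane 19 is treated with paraformaldehyde (THF, rt; dilute HCl work-up) to give (2E)-3-methyl-5-[(1S)-2,6,6-trimethylcyclohex-2-en-1-yl]pent-2-en-1-ol F5. PBr3 (Et2O, −10 °C) converts it into (6S)-6-[(3E)-5-bromo-3-methylpent-3-en-1-yl]-1,5,5-trimethylcyclohex-1-ene F6. Aryllithium 15, made from 14 with n-BuLi/TMEDA, is allylated by F6 in the presence of CuBr·SMe2 (THF, −78 → 0 °C) by SN2 at the primary allylic carbon to give 20.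

Step 15 (regioselective mono-hydrolysis; risk of the wrong methoxy being cleaved or of double hydrolysis). The fallback sets out from 21 and comes back at 22. Both methyl groups are removed and one is put back under thermodynamic control. Excess aqueous NaOH (EtOH, 50 °C, then HCl) converts 21 into 2,5-dihydroxy-3-{(2E)-3-methyl-5-[(1S)-2,6,6-trimethylcyclohex-2-en-1-yl]pent-2-en-1-yl}cyclohexa-2,5-diene-1,4-dione F7. F7 in MeOH with catalytic BF3·OEt2 at rt undergoes acid-catalysed vinylogous esterification only at the oxygen remote from the side chain (the flanked position is hindered), giving 22.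

**Further compounds**
F1 | step 3 | (1R)-2,4,4-trimethylcyclohex-2-en-1-yl acetate | CC(=O)O[C@H]1C(C)=CC(C)(C)CC1
F2 | step 3 | (6R)-1,3,3-trimethyl-6-({1-[(trimethylsilyl)oxy]ethenyl}oxy)cyclohex-1-ene | C=C(O[Si](C)(C)C)O[C@H]1C(C)=CC(C)(C)CC1
F3 | step 3 | trimethylsilyl 2-[(1S)-2,6,6-trimethylcyclohex-2-en-1-yl]acetate | C[Si](C)(C)OC(=O)C[C@@H]1C(C)=CCCC1(C)C
F4 | step 3 | 2-[(1S)-2,6,6-trimethylcyclohex-2-en-1-yl]acetic acid | OC(=O)C[C@@H]1C(C)=CCCC1(C)C
F5 | step 13 | (2E)-3-methyl-5-[(1S)-2,6,6-trimethylcyclohex-2-en-1-yl]pent-2-en-1-ol | OC/C=C(\C)CC[C@@H]1C(C)=CCCC1(C)C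
F6 | step 13 | (6S)-6-[(3E)-5-bromo-3-methylpent-3-en-1-yl]-1,5,5-trimethylcyclohex-1-ene | BrC/C=C(\C)CC[C@@H]1C(C)=CCCC1(C)C
F7 | step 15 | 2,5-dihydroxy-3-{(2E)-3-methyl-5-[(1S)-2,6,6-trimethylcyclohex-2-en-1-yl]pent-2-en-1-yl}cyclohexa-2,5-diene-1,4-dione | OC1=CC(=O)C(O)=C(C/C=C(\C)CC[C@@H]2C(C)=CCCC2(C)C)C1=O
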